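**Retrosynthetic overview**

1. The target is (2S)-7-hydroxy-4'-(geranyloxy)flavanone 16. Its C4 ketone and free 7-OH are unmasked last from the (2S,4S)-4-ethoxy-7-silyloxyflavan 13 by hydrolysis, oxidation and desilylation.
2. Key disconnection: C2–C3 and C4–C4a of ring C (the pyran ring), by a cationic formal [4+2] (oxa-Povarov) between ethyl vinyl ether 10 and an O-aryl oxocarbenium ion. The feature used: once C2 is an oxocarbenium carbon on a resorcinol-derived aryl ether, C2, O1, C8a and C4a form a 2-oxadiene, and C4a of ring A lies para to the C7 oxygen, so it is nucleophilic enough to close C4–C4a.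
3. The cation is released from the achiral diaryl acetal 9, which carries two identical 3-silyloxyphenoxy groups. A mixed alkyl aryl acetal would tend to expel the phenol and give the more stable O-alkyl cation; 9 can only give the O-aryl cation and returns one equivalent of phenol 2.
4. Acetal 9 comes from gem-dichloride 6 (made from 4-(geranyloxy)benzaldehyde 5) and two equivalents of mono-silylated resorcinol 2.
5. Ring order: rings A and B are bought (resorcinol, 4-hydroxybenzaldehyde); ring C is the only ring made, in step 5.

Key step: step 5

Assumption: geranyl means (2E)-3,7-dimethylocta-2,6-dien-1-yl, and the sense of induction of the chiral acid cannot be predicted, so whichever enantiomer furnishes 2S is the one used.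

**Route**

Step 1
Reactants: 1 resorcinol (3 equiv)
Product: 2 3-(triisopropylsilyloxy)phenol
Conditions: triisopropylsilyl chloride (1.0 equiv), imidazole, DMF, 0 °C to rt; aqueous wash removes excess 1
Reagents that add atoms: triisopropylsilyl chloride, CC(C)[Si](Cl)(C(C)C)C(C)C
Why: Silyl ether formation under imidazole catalysis on a symmetric diphenol; with resorcinol in threefold excess and the bulky silyl chloride as limiting reagent the mono-ether should dominate, and the water-soluble excess resorcinol is washed out.

Step 2
Reactants: 3 4-hydroxybenzaldehyde, 4 geranyl bromide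
Product: 5 4-(geranyloxy)benzaldehyde
Conditions: K2CO3, DMF, rt
Reagents that add atoms: none
Why: Williamson ether synthesis; the phenoxide displaces the primary allylic bromide by SN2, which keeps the E alkene and leaves the aldehyde untouched.

Step 3
Reactants: 5 4-(geranyloxy)benzaldehyde
Product: 6 1-(dichloromethyl)-4-(geranyloxy)benzene
Conditions: (COCl)2 (1.3 equiv), Ph3PO (15 mol %), dry CHCl3, rt; evaporate, use crude at once
Reagents that add atoms: oxalyl chloride, O=C(Cl)C(Cl)=O
Why: Appel-type deoxydichlorination of an aldehyde catalysed by Ph3PO; oxalyl chloride turns Ph3PO into Ph3PCl2, which replaces the carbonyl oxygen by two chlorides and returns Ph3PO without forming HCl, so the geranyl alkenes and the allyl aryl ether should survive.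

Step 4
Reactants: 6 1-(dichloromethyl)-4-(geranyloxy)benzene, 2 3-(triisopropylsilyloxy)phenol (2.3 equiv)
Product: 9 1-(geranyloxy)-4-{bis[3-(triisopropylsilyloxy)phenoxy]methyl}benzene, via sodium 3-(triisopropylsilyloxy)phenoxide 7 (not isolated), via alpha-chloro aryl ether 8 (not isolated)
Conditions: 2, NaH (2.3 equiv), THF, 0 °C; then 6 in THF/DMF, −20 °C to rt; NaHCO3 work-up, Et3N-treated silica
Reagents that add atoms: none
Why: Twofold Williamson-type O-alkylation at a benzylic carbon made cation-like by the para-alkoxy group; the first phenoxide gives alpha-chloro ether 8, which ionises more easily than 6 and takes up the second phenoxide at oxygen, and the basic medium protects the acid-labile diaryl acetal.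

Step 5
Reactants: 9 1-(geranyloxy)-4-{bis[3-(triisopropylsilyloxy)phenoxy]methyl}benzene, 10 ethyl vinyl ether (3 equiv)
Product: 13 (2S,4S)-4-ethoxy-2-[4-(geranyloxy)phenyl]-7-(triisopropylsilyloxy)chromane, via O-aryl oxocarbenium ion 11 (not isolated), via ethoxycarbenium ion 12 (not isolated)
Conditions: imidodiphosphorimidate Brønsted acid built from two like-configured 3,3'-bis[3,5-bis(trifluoromethyl)phenyl]-BINOL units with N-triflyl groups on both phosphorus atoms (5 mol %, in the antipode that leads to the 2S series), 10 added in portions, 4 Å MS, toluene, −78 °C; Et3N quench at −78 °C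
Reagents that add atoms: none
Why: Proposed new method: the strong chiral acid protonates one aryloxy oxygen of 9 and releases phenol 2, leaving O-aryl oxocarbenium ion 11 paired with the confined chiral anion; the CH2 terminus of 10 adds to C2 (C2–C3 bond) to give ethoxycarbenium ion 12, ring-A carbon C4a captures it (C4–C4a bond) in a Friedel–Crafts closure, and loss of the arenium proton returns the acid. The closest known reaction types are the racemic Lewis-acid-promoted oxa-Povarov reaction of aryl oxocarbenium ions with alkenes and the chiral-acid-catalysed Povarov reaction of N-aryl imines with vinyl ethers; an enantioselective oxygen version is not known. Ring C closes in a six-membered closure that is exo with respect to the C4 oxocarbenium bond (6-exo-trig) through a chair-like transition state. C2 is set in the first C–C bond formation by the chiral counter-anion, which shields one face of the planar cation 11 (catalyst control); C4 is set by the chair closure that puts the C2 aryl and C4 ethoxy groups cis (substrate control), and this centre is erased in step 7. The step needs (a) ionisation to the O-aryl cation, secured by the two identical aryloxy groups of 9, (b) ring closure faster than addition of a second vinyl ether, secured by the electron-rich ring A and the portionwise addition of 10, and (c) closure para and not ortho to the silyloxy group, secured by the bulk of the triisopropylsilyl group. The para-geranyloxyphenyl group makes ionisation easy at −78 °C, where the geranyl alkenes should not be protonated.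

Step 6
Reactants: 13 (2S,4S)-4-ethoxy-2-[4-(geranyloxy)phenyl]-7-(triisopropylsilyloxy)chromane
Product: 14 (2S,4RS)-2-[4-(geranyloxy)phenyl]-7-(triisopropylsilyloxy)chroman-4-ol (C4 epimers)
Conditions: 0.1 M HCl, THF/H2O (3:1), 0 °C to rt; NaHCO3 quench as soon as 13 is consumed
Reagents that add atoms: water, O
Why: SN1 solvolysis (acid-catalysed exchange of the ether for water); positive charge at C4 is stabilised by the para silyloxy group and the ortho ring oxygen of ring A, so the ethoxy group should be exchanged in dilute acid that leaves the less activated C2–O1 bond, the aryl silyl ether and the geranyl ether alone, and the C4 configuration does not matter.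

Step 7
Reactants: 14 (2S,4RS)-2-[4-(geranyloxy)phenyl]-7-(triisopropylsilyloxy)chroman-4-ol
Product: 15 (2S)-2-[4-(geranyloxy)phenyl]-7-(triisopropylsilyloxy)chroman-4-one
Conditions: activated MnO2 (excess), CH2Cl2, rt
Reagents that add atoms: none
Why: MnO2 oxidation of a benzylic alcohol under neutral heterogeneous conditions; both C4 epimers converge on the ketone, the geranyl alkenes carry no allylic hydroxyl and are not touched, and without base C2 cannot be lost by ring opening to the chalcone.

Step 8
Reactants: 15 (2S)-2-[4-(geranyloxy)phenyl]-7-(triisopropylsilyloxy)chroman-4-one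
Product: 16 (2S)-2-[4-(geranyloxy)phenyl]-7-hydroxychroman-4-one (CNP0302343.1)
Conditions: Bu4NF (1.1 equiv), AcOH (1.2 equiv), THF, 0 °C
Reagents that add atoms: none
Why: Fluoride-induced cleavage of an aryl silyl ether, fast here because the leaving phenoxide is para to the ketone; acetic acid buffers the medium so the freed phenoxide is protonated at once and the base-induced retro-oxa-Michael opening that would racemise C2 is suppressed.

**Compound list**

1 | resorcinol | Oc1cccc(O)c1 | starting material
2 | 3-(triisopropylsilyloxy)phenol | Oc1cccc(O[Si](C(C)C)(C(C)C)C(C)C)c1 | intermediate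
3 | 4-hydroxybenzaldehyde | O=Cc1ccc(O)cc1 | starting material
4 | geranyl bromide, (2E)-1-bromo-3,7-dimethylocta-2,6-diene | CC(C)=CCC/C(C)=C/CBr | starting material
5 | 4-(geranyloxy)benzaldehyde | CC(C)=CCC/C(C)=C/COc1ccc(C=O)cc1 | intermediate
6 | 1-(dichloromethyl)-4-(geranyloxy)benzene | CC(C)=CCC/C(C)=C/COc1ccc(C(Cl)Cl)cc1 | intermediate
7 | sodium 3-(triisopropylsilyloxy)phenoxide (formed in the flask) | [Na+].[O-]c1cccc(O[Si](C(C)C)(C(C)C)C(C)C)c1 | intermediate
8 | rac-1-{chloro[3-(triisopropylsilyloxy)phenoxy]methyl}-4-(geranyloxy)benzene (formed in the flask) | CC(C)=CCC/C(C)=C/COc1ccc(C(Cl)Oc2cccc(O[Si](C(C)C)(C(C)C)C(C)C)c2)cc1 | intermediate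
9 | 1-(geranyloxy)-4-{bis[3-(triisopropylsilyloxy)phenoxy]methyl}benzene (achiral diaryl acetal) | CC(C)=CCC/C(C)=C/COc1ccc(C(Oc2cccc(O[Si](C(C)C)(C(C)C)C(C)C)c2)Oc2cccc(O[Si](C(C)C)(C(C)C)C(C)C)c2)cc1 | intermediate
10 | ethyl vinyl ether | C=COCC | starting material
11 | O-aryl oxocarbenium ion, {[4-(geranyloxy)phenyl]methylidene}[3-(triisopropylsilyloxy)phenyl]oxonium, ion pair with the catalyst anion (formed in the flask) | CC(C)=CCC/C(C)=C/COc1ccc(C=[O+]c2cccc(O[Si](C(C)C)(C(C)C)C(C)C)c2)cc1 | intermediate
12 | ethoxycarbenium ion, ethyl{(3S)-3-[4-(geranyloxy)phenyl]-3-[3-(triisopropylsilyloxy)phenoxy]propylidene}oxonium, ion pair with the catalyst anion (formed in the flask) | CC(C)=CCC/C(C)=C/COc1ccc([C@H](CC=[O+]CC)Oc2cccc(O[Si](C(C)C)(C(C)C)C(C)C)c2)cc1 | intermediate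
13 | (2S,4S)-4-ethoxy-2-[4-(geranyloxy)phenyl]-7-(triisopropylsilyloxy)chromane (2,4-cis) | CC(C)=CCC/C(C)=C/COc1ccc([C@@H]2C[C@H](OCC)c3ccc(O[Si](C(C)C)(C(C)C)C(C)C)cc3O2)cc1 | intermediate
14 | (2S,4RS)-2-[4-(geranyloxy)phenyl]-7-(triisopropylsilyloxy)chroman-4-ol | CC(C)=CCC/C(C)=C/COc1ccc([C@@H]2CC(O)c3ccc(O[Si](C(C)C)(C(C)C)C(C)C)cc3O2)cc1 | intermediate
15 | (2S)-2-[4-(geranyloxy)phenyl]-7-(triisopropylsilyloxy)chroman-4-one | CC(C)=CCC/C(C)=C/COc1ccc([C@@H]2CC(=O)c3ccc(O[Si](C(C)C)(C(C)C)C(C)C)cc3O2)cc1 | intermediate
16 | (2S)-2-[4-(geranyloxy)phenyl]-7-hydroxychroman-4-one | CC(C)=CCC/C(C)=C/COc1ccc([C@@H]2CC(=O)c3ccc(O)cc3O2)cc1 | target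

**Step count**

Total: 8 steps. Longest linear sequence: 7 steps (steps 2 to 8, from 4-hydroxybenzaldehyde); step 1 is a one-step branch that joins at step 4.

**Steps most likely to fail**

Step 5 (key step). Three processes may defeat it: poor facial selectivity in the addition to the planar cation, cationic oligomerisation of the vinyl ether in place of ring closure, and intermolecular Friedel–Crafts capture of the cations by the released phenol. The fallback uses known chemistry and buys ring C instead of making it. It sets out from geranyl bromide 4. Commercial 4-hydroxyphenylboronic acid pinacol ester would be alkylated with 4 (K2CO3, DMF) to 2-[4-(geranyloxy)phenyl]-4,4,5,5-tetramethyl-1,3,2-dioxaborolane F1. Commercial 7-hydroxychromone would be silylated (triisopropylsilyl chloride, imidazole, DMF) to 7-(triisopropylsilyloxy)-4H-chromen-4-one F2. A rhodium-catalysed asymmetric conjugate addition of F1 to F2 ([RhCl(C2H4)2]2, a chiral diene such as 2,5-diphenylbicyclo[2.2.2]octa-2,5-diene in the enantiomer that gives 2S, aqueous K3PO4, dioxane, rt) should set C2 under ligand control. It comes back to the route at 15, before step 8.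

Step 4. The cation-like benzylic chloride may alkylate the ambident phenoxide at carbon, or the labile gem-dichloride may be hydrolysed before the second substitution. The fallback builds the acetal one C–O bond at a time and sets out from aldehyde 5. Trimethyl orthoformate in methanol with catalytic pyridinium p-toluenesulfonate should give 1-(dimethoxymethyl)-4-(geranyloxy)benzene F3. Acetyl chloride would convert this into rac-1-[chloro(methoxy)methyl]-4-(geranyloxy)benzene F4. Addition of F4 to one equivalent of phenoxide 7 should give rac-1-(geranyloxy)-4-{methoxy[3-(triisopropylsilyloxy)phenoxy]methyl}benzene F5. Both enantiomers of F5 give the same cation, so F5 would be put through step 5 in place of 9, with 5 Å sieves to hold the methanol, and the route is rejoined at 13. The price is weaker control of the ionisation, because loss of the phenol competes with loss of methanol.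

Step 6. The C4 cation may lose a proton from C3 and give the flav-3-ene instead of capturing water, or prolonged acid may open the C2–O1 bond and erode the C2 configuration. The fallback is oxidative instead of solvolytic and sets out from 13. 2,3-Dichloro-5,6-dicyano-1,4-benzoquinone (1.1 equiv) in CH2Cl2 and pH 7 buffer at 0 °C should abstract hydride from C4, the most electron-rich benzylic ether position. Water then adds and the hemiketal collapses to the ketone with loss of ethanol, which is the known oxidative cleavage of electron-rich benzylic ethers. It comes back to the route at 15 and makes step 7 unnecessary.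

**Further compounds**

F1 | step 5 | 2-[4-(geranyloxy)phenyl]-4,4,5,5-tetramethyl-1,3,2-dioxaborolane | CC(C)=CCC/C(C)=C/COc1ccc(B2OC(C)(C)C(C)(C)O2)cc1
F2 | step 5 | 7-(triisopropylsilyloxy)-4H-chromen-4-one | O=c1ccoc2cc(O[Si](C(C)C)(C(C)C)C(C)C)ccc12
F3 | step 4 | 1-(dimethoxymethyl)-4-(geranyloxy)benzene | CC(C)=CCC/C(C)=C/COc1ccc(C(OC)OC)cc1
F4 | step 4 | rac-1-[chloro(methoxy)methyl]-4-(geranyloxy)benzene | CC(C)=CCC/C(C)=C/COc1ccc(C(Cl)OC)cc1
F5 | step 4 | rac-1-(geranyloxy)-4-{methoxy[3-(triisopropylsilyloxy)phenoxy]methyl}benzene | CC(C)=CCC/C(C)=C/COc1ccc(C(OC)Oc2cccc(O[Si](C(C)C)(C(C)C)C(C)C)c2)cc1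
F0 | step 6 | none | none
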